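The free catalyst is what I count: its turnover number N is the amount of product made per amount of catalyst charged. Counting left-handed product, the delta run reads N = 16.2 at 50.0 min.

| setting | delta | Sunday's | Wednesday's |
|---|---|---|---|
| left-handed substrate | 0.067 M | 0.10 M | 0.10 M |
| right-handed substrate | 0.067 M | 0.10 M | 0.10 M |
| reagent | 0.080 M | 0.0500 M | 0.0800 M |
| free catalyst | 1 mM | 1.0 mM | 1.0 mM |
| impurity | 0.40 mM | 0.12 mM | 0.40 mM |
| temperature | −20 °C | −20 °C | −20 °C |
| remark | run made earlier |  |  |
| time |  | 2.0 h | 4.0 h |

delta run (percent of the left-handed substrate and right-handed substrate together charged)

| time / min | left-handed product / % | left-handed substrate / % |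
|---|---|---|
| 6.00 | 2.6 | 47.9 |
| 15.0 | 5.7 | 44.4 |
| 30.0 | 8.0 | 40.8 |
| 50.0 | 12.1 | 38.2 |

(scatter of a reading: 0.5 percentage points)

- free catalyst is single-handed; left-handed substrate and right-handed substrate are mirror images of each other, charged as a racemate, each of them at the stated concentration
- no earlier run changes the charge of impurity; that part of a forecast is a guess

- which of the two ends with the higher amount of left-handed product, in percent of the left-handed substrate and right-handed substrate together charged ("neither" if they lie within 2 percentage points) (Sunday's / Wednesday's / neither)
- left-handed product at the end, in percent of the left-handed substrate and right-handed substrate together charged, Sunday's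
- left-handed product at the end, in percent of the left-handed substrate and right-handed substrate together charged, Wednesday's

I start with the main step alone: reagent and left-handed substrate meet on the free catalyst, which comes back. The first reading gives a rate constant at this catalyst charge of 0.108 M⁻¹ min⁻¹, a rough value given the scatter. Held at its starting rate, Wednesday's flask would count 208 turnovers and Sunday's 65.0. Each turnover takes one reagent, though, so the reagent charge over the catalyst charge is a turnover ceiling: 80.0 for Wednesday's and 50.0 for Sunday's. Both starting-rate counts pass it, which makes reagent the limiting reagent of this first picture, with 40.0 % of left-handed product for Wednesday's and 25.0 % for Sunday's.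

Next I add catalyst loss. In the delta run the readings put the rate of left-handed turnover at 0.581 min⁻¹ up to the first reading and 0.275 min⁻¹ between the last two, a ratio of 0.473. The left-handed substrate read last and the reagent reckoned from the left-handed product give a ratio of 0.636, so the rate ratio is the lower, though with this scatter that is a weak sign of catalyst loss. My guess is that each impurity removes one catalyst, which leaves a working share of 0.600 on Wednesday's and 0.880 on Sunday's. The second-order law, with that share held from the start, then gives 25.9 % for Wednesday's and 15.2 % for Sunday's.

The right-handed substrate may also take reagent, and the delta run reads neither it nor a right-handed product, so I take these figures as probably high and commit to Wednesday's ahead.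

The forecast, holding that “less impurity means slower decay”, says Wednesday's, with 13.5 % (9.5 % to 17.5 %) for Sunday's and 21 % (15 % to 29 %) for Wednesday's, below my figures.

The simulation gives Wednesday's ahead, with 12.5 % for Sunday's and 20.2 % for Wednesday's.

    2 free catalyst → spent catalyst C (k = 0.0210 M⁻¹ s⁻¹, Ea = 56.0 kJ mol⁻¹)
    reagent + free catalyst + right-handed substrate → free catalyst + right-handed product (k = 1.40 M⁻² s⁻¹, Ea = 40.0 kJ mol⁻¹)
    reagent + free catalyst + left-handed substrate → free catalyst + left-handed product (k = 2.40 M⁻² s⁻¹, Ea = 37.0 kJ mol⁻¹)
    free catalyst + impurity → spent catalyst A (k = 2.40 M⁻¹ s⁻¹, Ea = 40.0 kJ mol⁻¹)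
    free catalyst → spent catalyst B (k = 3.20 × 10⁻⁵ s⁻¹, Ea = 86.0 kJ mol⁻¹)
    (constants at −20 °C)

In Wednesday's flask at 2.00 h the impurity stands at 0.0140 % of its charge, spent catalyst A at 40.0 % of the catalyst and free catalyst at 39.8 %. By 4.00 h free catalyst is down to 28.5 % while both substrates go on taking reagent, and 20.2 % of left-handed with 13.0 % of right-handed product counts 66.5 turnovers against the ceiling of 80.0. Sunday's flask counts 40.6 against 50.0, and its neighbour with 0.030 M of reagent counts 24.9 against 30.0.

The earlier runs and the new flask come from a simulation with made-up constants, and the scatter is random.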